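The beta run, charged at half the concentration of the zeta run, kept 76.6% of target in target plus side product A at its last reading, more than the 66.2% of the zeta run. So the next run had to be a feed, and I had to decide which reagent to feed.

| setting | zeta | beta | gamma | noon | spring | autumn |
|---|---|---|---|---|---|---|
| substrate | 0.40 M | 0.20 M | 0.30 M | 0.40 M | 0.40 M (fed, over 2.0 h) | 0.40 M |
| partner | 1.1 equiv | 1.1 equiv | 1.1 equiv | 1.10 equiv | 1.10 equiv | 1.10 equiv (fed, over 2.0 h) |
| remark | run made earlier | run made earlier | run made earlier | everything together at the start | all else is in the flask from the start; the feed brings no volume worth counting | all else is in the flask from the start; the feed brings no volume worth counting |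
| time |  |  |  | 3.0 h | 3.0 h | 3.0 h |

| run | time / h | target / % | side product A / % |
|---|---|---|---|
| zeta | 0.250 | 1.3 | 1.6 |
| zeta | 0.833 | 16.2 | 10.7 |
| zeta | 1.33 | 23.5 | 15.8 |
| zeta | 2.00 | 32.8 | 16.5 |
| zeta | 3.00 | 35.9 | 18.3 |
| beta | 0.200 | 1.3 | 0.6 |
| beta | 0.667 | 10.0 | 3.2 |
| beta | 1.00 | 19.1 | 6.6 |
| beta | 1.50 | 27.7 | 10.9 |
| beta | 2.50 | 40.0 | 12.2 |
| gamma | 0.200 | 0.5 | 0 |
| gamma | 0.333 | 5.6 | 1.8 |
| gamma | 0.667 | 10.6 | 5.6 |
| gamma | 1.33 | 25.3 | 12.2 |
| gamma | 2.50 | 40.1 | 14.9 |

(each reading ± 1 percentage point)

- what was read earlier has a scatter of 1 percentage point, one standard deviation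

- the flask with the highest share of target in target plus side product A ("all alike" if they lie within 1.5 percentage points) (noon / spring / autumn / all alike)
- share of target in target plus side product A at the end, noon
- share of target in target plus side product A at the end, spring
- share of target in target plus side product A at the end, autumn

I took ρ, side product A over target at the last reading, and divided it by the partner charged:

σ(zeta) = 1.16 L mol⁻¹
σ(beta) = 1.39 L mol⁻¹
σ(gamma) = 1.13 L mol⁻¹
mean σ = 1.22 L mol⁻¹

This σ, the ratio of side product A to target per mole per litre of partner charged, is my selectivity factor, read with the scatter of the readings. But these runs all had 1.1 equiv, so substrate and partner moved together and σ cannot name the reagent.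

I replaced the curve by its mean. A reagent fed steadily stands, before any use, at a mean of 0.5 of its charge during the feed. I accepted the error of assuming that use takes the same fraction in fed and batch flasks, with c the partner charged, 0.440 M:

ρ, batch = σ·c = 0.538, share 65.0%
ρ, fed = 0.5·σ·c = 0.269, share 78.8%

The flask feeding the reagent that carries the order should give the higher share, the other the lower. That gap of 14 percentage points stands against a scatter of 1 point, so I decided to run both feeds at unchanged equivalents, with noon as control.

The forecast chose spring: noon 66% (63% to 69%), spring 78% (66% to 86%), autumn 58% (46% to 80%), on the words “I assume the likeliest case, substrate self-reaction.” My reckoning names no reagent, so it differs there.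

The flasks gave noon 66.7%, spring 63.1% and autumn 77.6%.

    substrate → intermediate A (k = 0.0210 min⁻¹)
    partner + intermediate A → target (k = 0.0160 L mol⁻¹ min⁻¹)
    partner + intermediate A ⇌ intermediate B (K = 2.30 L mol⁻¹, k = 0.200 L mol⁻¹ min⁻¹)
    partner + intermediate B → side product A (k = 0.240 L mol⁻¹ min⁻¹)
    intermediate B → target (k = 0.0800 min⁻¹)
    substrate + intermediate B → side product B (k = 0.430 L mol⁻¹ min⁻¹)

The upper place went to autumn, the partner feed, whose ρ was 0.289 against my 0.269. In autumn at 0.450 h, substrate had a half-life of 0.55 h by its step to intermediate A, shorter than the 0.76 h of intermediate A by the forward step alone with partner to intermediate B. After 1.50 h autumn held 34.2% of intermediate A against 15.4% in noon, and 5.90% of side product A against 15.5% in noon. For the autumn neighbour with 1.90 equiv of partner, σ reckons a share of 68.3%, and that flask gave 63.8%.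

The earlier runs and the new flask come from a simulation for substances that don't exist; scatter was added.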